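**Assumption:** commercial pristimerin and commercial (2R,5R)-(+)-dihydrocarvone (trans isomer, freed of its C2 epimer if bought as the n/iso mixture) count as starting materials; explanations use guaiane locants (C1–C15) for the sesquiterpene half and friedelane locants for the triterpene half.

## Retrosynthetic overview

1. The 1,4-dioxane is formed last, by hetero-Diels–Alder addition of the o-quinone of catechol 13 (O=C3–C2=O) across the C1=C5 alkene of a 10-epi-guaiane; the C3=C4 alkene is then revealed by dehydrating a C4 methyl carbinol.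
2. Triterpene half (rings A–E bought intact): pristimerin → reductive acetylation → C6 oxidation → deacetylation.
3. Sesquiterpene half: (2R,5R)-dihydrocarvone already carries C7 and C10 in the required trans relationship; one-carbon ring expansion gives the seven-membered ring as a regiodefined enol triflate.
4. Carbonylative Stille coupling and Nazarov cyclisation add the cyclopentenone; MeLi installs C15.
5. Ring order: cycloheptene → cyclopentene → dioxane.

## Route

**Step 1**
Reactants: 1 (2R,5R)-2-methyl-5-(prop-1-en-2-yl)cyclohexan-1-one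
Product: 2 (2R,5R)-1-(dibromomethyl)-2-methyl-5-(prop-1-en-2-yl)cyclohexan-1-ol (both C1 epimers)
Conditions: CH2Br2, LiN(iPr)2, THF, −78 °C; H2O
Reagents that add atoms: dibromomethane BrCBr
Why: 1,2-addition of dibromomethyllithium (made in situ, faster than enolisation at −78 °C) gives the carbinol needed for a β-oxido carbenoid ring expansion; the new carbinol centre becomes sp2 in step 2 and C2/C5 are untouched.

**Step 2**
Reactants: 2 (2R,5R)-1-(dibromomethyl)-2-methyl-5-(prop-1-en-2-yl)cyclohexan-1-ol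
Product: 5 (3R,6R)-3-methyl-6-(prop-1-en-2-yl)cyclohept-1-en-1-yl trifluoromethanesulfonate, via bromo(lithio)methyl lithium alkoxide 3 (not isolated), via ring-expanded lithium enolate 4 (not isolated)
Conditions: n-BuLi (2.2 equiv), THF, −78 → 0 °C; then PhNTf2, −78 °C → rt
Reagents that add atoms: N-phenylbis(trifluoromethanesulfonimide) O=S(=O)(N(c1ccccc1)S(=O)(=O)C(F)(F)F)C(F)(F)F
Why: Br/Li exchange gives a β-oxido carbenoid whose 1,2-shift (Nozaki–Yamamoto homologation; the more substituted carbon migrates, with retention) expands the ring and leaves the enolate double bond only toward the inserted CH, so O-triflation fixes the C5=C1 regiochemistry and moves the methyl stereocentre (C10) out of any enolisable position.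

**Step 3**
Reactants: 5 (3R,6R)-3-methyl-6-(prop-1-en-2-yl)cyclohept-1-en-1-yl trifluoromethanesulfonate
Product: 6 1-[(3R,6R)-3-methyl-6-(prop-1-en-2-yl)cyclohept-1-en-1-yl]prop-2-en-1-one
Conditions: Pd(PPh3)4 (3 mol%), LiCl, CO (1–3 atm), CH2=CHSnBu3, THF, 55 °C
Reagents that add atoms: carbon monoxide [C-]#[O+]; tributyl(vinyl)stannane C=C[Sn](CCCC)(CCCC)CCCC
Why: Stille carbonylative cross-coupling (oxidative addition of the vinyl triflate, CO insertion, vinyl transfer from tin) gives the cross-conjugated divinyl ketone without touching either stereocentre.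

**Step 4**
Reactants: 6 1-[(3R,6R)-3-methyl-6-(prop-1-en-2-yl)cyclohept-1-en-1-yl]prop-2-en-1-one
Product: 7 (4R,7R)-4-methyl-7-(prop-1-en-2-yl)-3,4,5,6,7,8-hexahydroazulen-1(2H)-one
Conditions: FeCl3 (1.2 equiv), CH2Cl2, −30 → 0 °C; NaHCO3 aq.
Reagents that add atoms: none
Why: Nazarov cyclisation (conrotatory electrocyclisation of the pentadienyl cation forming C1–C2, then proton loss to the thermodynamically preferred tetrasubstituted ring-fusion enone) erases the transient sp3 centre at C1, so no new stereocentre remains.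

**Step 5**
Reactants: 7 (4R,7R)-4-methyl-7-(prop-1-en-2-yl)-3,4,5,6,7,8-hexahydroazulen-1(2H)-one
Product: 8 (1S,4R,7R)-1,4-dimethyl-7-(prop-1-en-2-yl)-1,2,3,4,5,6,7,8-octahydroazulen-1-ol
Conditions: MeLi, Et2O, −78 °C; H2O; chromatography on Et3N-washed SiO2 (separation from the 1R epimer)
Reagents that add atoms: methyllithium C[Li]
Why: 1,2-addition of the hard nucleophile MeLi to the cyclopentenone gives the tertiary allylic alcohol; the remote stereocentres give no facial bias, so both carbinol epimers form and the (1S) epimer (OH on the face opposite the C10 methyl, guaiane 4β-OH) is the one carried on.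

**Step 6**
Reactants: 9 pristimerin
Product: 11 pristimerol diacetate, via pristimerol 10 (not isolated)
Conditions: Zn dust, Ac2O, NaOAc, 60 °C
Reagents that add atoms: acetic anhydride CC(=O)OC(C)=O
Why: Reductive acetylation: Zn reduces the quinone methide by two electrons (C6 is protonated) and the air-sensitive catechol is trapped in situ as its diacetate, protecting ring A for the next oxidation.

**Step 7**
Reactants: 11 pristimerol diacetate
Product: 12 aryl enone diacetate
Conditions: CrO3, 3,5-dimethylpyrazole, CH2Cl2, −20 °C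
Reagents that add atoms: chromium trioxide O=[Cr](=O)=O
Why: Allylic/benzylic oxidation of the only doubly activated methylene (C6, between the arene and the C7=C8 alkene; C9 and C14 are quaternary, so there is no other allylic C–H) gives the aryl enone.

**Step 8**
Reactants: 12 aryl enone diacetate
Product: 13 triterpene catechol
Conditions: K2CO3 (cat.), MeOH, 0 °C → rt, argon; AcOH quench
Reagents that add atoms: none
Why: Base-catalysed transesterification (Zemplén-type methanolysis) removes both aryl acetates; the hindered C29 methyl ester only exchanges methoxide for methoxide and the non-enolisable enone is inert.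

**Step 9**
Reactants: 13 triterpene catechol; 8 (1S,4R,7R)-1,4-dimethyl-7-(prop-1-en-2-yl)-1,2,3,4,5,6,7,8-octahydroazulen-1-ol
Product: 15 4β-hydroxy-3,4-dihydro benzodioxane adduct (guaiane 1S,4S,5S,7R,10R; O3–C1 / O2–C5), via o-quinone 14 (not isolated)
Conditions: 13, Ag2O, MgSO4, Et2O, 0 °C, dark, filter; then 8 (2 equiv), CH2Cl2, −20 °C → rt
Reagents that add atoms: none
Why: Ag2O dehydrogenates the catechol to the electron-poor o-quinone, which adds suprafacially across the electron-rich tetrasubstituted C1=C5 alkene (inverse-electron-demand hetero-Diels–Alder) to give the cis-fused dioxane; attack anti to the C10 methyl and syn to the hydrogen-bonding 4-OH is expected to set C1 and C5 (both S), with the more electrophilic O3 bonding to C1 and the OH-held O2 bonding to C5.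

**Step 10**
Reactants: 15 4β-hydroxy-3,4-dihydro benzodioxane adduct
Product: 16 target CNP0317749.1
Conditions: Burgess reagent (MeO2CN–SO2–NEt3 inner salt), PhH, 50 °C
Reagents that add atoms: none
Why: Burgess dehydration (syn-elimination of the tertiary sulfamate with the cis C3–H) gives the endocyclic C3=C4 alkene, since quaternary C5 offers no hydrogen and the cyclopentene is favoured over the exocyclic methylene, under neutral conditions that spare the tertiary allylic ether, the ester and the enone.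

## Compound list

1 | (2R,5R)-2-methyl-5-(prop-1-en-2-yl)cyclohexan-1-one, (+)-trans-dihydrocarvone | C=C(C)[C@@H]1CC[C@@H](C)C(=O)C1 | starting material
2 | (2R,5R)-1-(dibromomethyl)-2-methyl-5-(prop-1-en-2-yl)cyclohexan-1-ol, both C1 epimers | C=C(C)[C@@H]1CC[C@@H](C)C(O)(C(Br)Br)C1 | intermediate
3 | lithium (2R,5R)-1-[bromo(lithio)methyl]-2-methyl-5-(prop-1-en-2-yl)cyclohexan-1-olate (β-oxido carbenoid) | C=C(C)[C@@H]1CC[C@@H](C)C(O[Li])(C([Li])Br)C1 | intermediate (not isolated)
4 | lithium (3R,6R)-3-methyl-6-(prop-1-en-2-yl)cyclohept-1-en-1-olate | C=C(C)[C@@H]1CC[C@@H](C)C=C(O[Li])C1 | intermediate (not isolated)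
5 | (3R,6R)-3-methyl-6-(prop-1-en-2-yl)cyclohept-1-en-1-yl trifluoromethanesulfonate | C=C(C)[C@@H]1CC[C@@H](C)C=C(OS(=O)(=O)C(F)(F)F)C1 | intermediate
6 | 1-[(3R,6R)-3-methyl-6-(prop-1-en-2-yl)cyclohept-1-en-1-yl]prop-2-en-1-one | C=C(C)[C@@H]1CC[C@@H](C)C=C(C(=O)C=C)C1 | intermediate
7 | (4R,7R)-4-methyl-7-(prop-1-en-2-yl)-3,4,5,6,7,8-hexahydroazulen-1(2H)-one | C=C(C)[C@@H]1CC[C@@H](C)C2=C(C1)C(=O)CC2 | intermediate
8 | (1S,4R,7R)-1,4-dimethyl-7-(prop-1-en-2-yl)-1,2,3,4,5,6,7,8-octahydroazulen-1-ol (OH trans to the C4 methyl, cis to isopropenyl) | C=C(C)[C@@H]1CC[C@@H](C)C2=C(C1)[C@@](C)(O)CC2 | intermediate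
9 | pristimerin, methyl (9β,13α,14β,20α)-3-hydroxy-2-oxo-24-nor-D:A-friedooleana-1(10),3,5,7-tetraen-29-oate | CC1=C(O)C(=O)C=C2C1=CC=C1[C@@]2(C)CC[C@@]2(C)[C@@H]3C[C@](C)(C(=O)OC)CC[C@]3(C)CC[C@]12C | starting material
10 | pristimerol, methyl 2,3-dihydroxy-24-nor-D:A-friedooleana-1,3,5(10),7-tetraen-29-oate (natural configuration) | Oc1cc2c(c(C)c1O)CC=C1[C@@]2(C)CC[C@@]2(C)[C@@H]3C[C@](C)(C(=O)OC)CC[C@]3(C)CC[C@]12C | intermediate (not isolated)
11 | pristimerol 2,3-diacetate | CC(=O)Oc1cc2c(c(C)c1OC(C)=O)CC=C1[C@@]2(C)CC[C@@]2(C)[C@@H]3C[C@](C)(C(=O)OC)CC[C@]3(C)CC[C@]12C | intermediate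
12 | 2,3-diacetate of catechol 13 | CC(=O)Oc1cc2c(c(C)c1OC(C)=O)C(=O)C=C1[C@@]2(C)CC[C@@]2(C)[C@@H]3C[C@](C)(C(=O)OC)CC[C@]3(C)CC[C@]12C | intermediate
13 | methyl 2,3-dihydroxy-6-oxo-24-nor-D:A-friedooleana-1,3,5(10),7-tetraen-29-oate | Oc1cc2c(c(C)c1O)C(=O)C=C1[C@@]2(C)CC[C@@]2(C)[C@@H]3C[C@](C)(C(=O)OC)CC[C@]3(C)CC[C@]12C | intermediate
14 | methyl 2,3,6-trioxo-24-nor-D:A-friedooleana-1(10),4,7-trien-29-oate | O=C1C=C2C(=C(C)C1=O)C(=O)C=C1[C@@]2(C)CC[C@@]2(C)[C@@H]3C[C@](C)(C(=O)OC)CC[C@]3(C)CC[C@]12C | intermediate (not isolated)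
15 | 2,3-O-[(1S,4S,5S,7R,10R)-4-hydroxyguai-11-ene-1,5-diyl] diether of catechol 13 (O3–C1, O2–C5, cis-fused dioxane, 4-OH cis to the C5 oxygen) | C=C(C)[C@@H]1CC[C@@H](C)[C@@]23CC[C@](C)(O)[C@]2(C1)Oc1cc2c(c(C)c1O3)C(=O)C=C1[C@@]2(C)CC[C@@]2(C)[C@@H]3C[C@](C)(C(=O)OC)CC[C@]3(C)CC[C@]12C | intermediate
16 | CNP0317749.1 | C=C(C)[C@@H]1CC[C@@H](C)[C@@]23CC=C(C)[C@]2(C1)Oc1cc2c(c(C)c1O3)C(=O)C=C1[C@@]2(C)CC[C@@]2(C)[C@@H]3C[C@](C)(C(=O)OC)CC[C@]3(C)CC[C@]12C | target

## Totals and risks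

Total step count: 10.
Longest linear sequence: 7 steps (1 → 2 → 5 → 6 → 7 → 8 → 15 → 16).

The three steps most likely to fail:

1. **Step 9 (hetero-Diels–Alder).** The tetrasubstituted alkene of 8 sits next to a quaternary carbinol, and the regiochemistry (O3–C1 versus O3–C5) rests on a hydrogen-bond argument that opposes the inductive preference. The fallback sets out from enone 7 and returns at target 16, using a less hindered, reagent-set secondary alcohol and installing C15 only after the coupling. Reduction of 7 with (R)-2-methyl-CBS-oxazaborolidine and catecholborane (toluene, −78 °C) gives (1S,4R,7R)-4-methyl-7-(prop-1-en-2-yl)-1,2,3,4,5,6,7,8-octahydroazulen-1-ol F9. Its OH directs the cycloaddition with o-quinone 14 (made from 13 as in step 9) to give the secondary-alcohol adduct F10. Dess–Martin periodinane gives the C4 ketone F11, which can enolise only toward C3. KN(SiMe3)2/PhNTf2 (THF, −78 °C) gives the enol triflate F12. Negishi methylation (MeZnCl, Pd(PPh3)4, THF, 50 °C) then gives 16 with the C3=C4 position fixed, and step 10 is no longer needed.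

2. **Step 2 (carbenoid ring expansion and enolate triflation).** The wrong carbon may migrate, or the enolate may not be trapped cleanly. The fallback sets out from 1 and returns at divinyl ketone 6, placing the inserted carbon on the other side of the carbonyl and carrying it as an ester. Ethyl diazoacetate/BF3·OEt2 (CH2Cl2, 0 °C; the less substituted CH2 migrates) gives ethyl (3R,6R)-3-methyl-2-oxo-6-(prop-1-en-2-yl)cycloheptane-1-carboxylate F1. NaH/PhNTf2 gives ethyl (3R,6R)-3-methyl-6-(prop-1-en-2-yl)-2-(trifluoromethanesulfonyloxy)cyclohept-1-ene-1-carboxylate F2. Pd(OAc)2/PPh3/HCO2H/Bu3N reduction gives ethyl (3R,6R)-3-methyl-6-(prop-1-en-2-yl)cyclohept-1-ene-1-carboxylate F3. MeNH(OMe)·HCl/iPrMgCl gives (3R,6R)-N-methoxy-N,3-dimethyl-6-(prop-1-en-2-yl)cyclohept-1-ene-1-carboxamide F4, and CH2=CHMgBr (THF, 0 °C, cold acidic quench) gives 6. This takes five steps instead of three.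

3. **Step 4 (Nazarov cyclisation).** An unactivated vinyl ketone needs a strong Lewis acid, which threatens the isopropenyl group and invites polymerisation. The fallback sets out from triflate 5 and returns at enone 7 by an acid-free hydroacylation route. Formylation (Pd(PPh3)4, CO, Bu3SnH, LiCl, THF, 50 °C) gives (3R,6R)-3-methyl-6-(prop-1-en-2-yl)cyclohept-1-ene-1-carbaldehyde F5. Conjugate addition of (CH2=CH)2CuLi (Et2O, −78 °C) gives (3R,6R)-2-ethenyl-3-methyl-6-(prop-1-en-2-yl)cycloheptane-1-carbaldehyde F6 (the new centres are erased later). Intramolecular hydroacylation with [Rh(dppe)]BF4 (CH2Cl2, rt) closes the five-membered ring to (4R,7R)-4-methyl-7-(prop-1-en-2-yl)octahydroazulen-1(2H)-one F7. Me3SiCl/NaI/Et3N (MeCN) gives the more substituted enol silane trimethyl{[(4R,7R)-4-methyl-7-(prop-1-en-2-yl)-2,3,3a,4,5,6,7,8-octahydroazulen-1-yl]oxy}silane F8, and Saegusa–Ito oxidation (Pd(OAc)2, MeCN) gives 7.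

## Further compounds

F1 | step 2 | ethyl (3R,6R)-3-methyl-2-oxo-6-(prop-1-en-2-yl)cycloheptane-1-carboxylate (C1 epimers/enol) | C=C(C)[C@@H]1CC[C@@H](C)C(=O)C(C(=O)OCC)C1
F2 | step 2 | ethyl (3R,6R)-3-methyl-6-(prop-1-en-2-yl)-2-(trifluoromethanesulfonyloxy)cyclohept-1-ene-1-carboxylate | C=C(C)[C@@H]1CC[C@@H](C)C(OS(=O)(=O)C(F)(F)F)=C(C(=O)OCC)C1
F3 | step 2 | ethyl (3R,6R)-3-methyl-6-(prop-1-en-2-yl)cyclohept-1-ene-1-carboxylate | C=C(C)[C@@H]1CC[C@@H](C)C=C(C(=O)OCC)C1
F4 | step 2 | (3R,6R)-N-methoxy-N,3-dimethyl-6-(prop-1-en-2-yl)cyclohept-1-ene-1-carboxamide | C=C(C)[C@@H]1CC[C@@H](C)C=C(C(=O)N(C)OC)C1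
F5 | step 4 | (3R,6R)-3-methyl-6-(prop-1-en-2-yl)cyclohept-1-ene-1-carbaldehyde | C=C(C)[C@@H]1CC[C@@H](C)C=C(C=O)C1
F6 | step 4 | (3R,6R)-2-ethenyl-3-methyl-6-(prop-1-en-2-yl)cycloheptane-1-carbaldehyde (C1/C2 mixture) | C=C(C)[C@@H]1CC[C@@H](C)C(C=C)C(C=O)C1
F7 | step 4 | (4R,7R)-4-methyl-7-(prop-1-en-2-yl)octahydroazulen-1(2H)-one (ring-fusion mixture) | C=C(C)[C@@H]1CC[C@@H](C)C2CCC(=O)C2C1
F8 | step 4 | trimethyl{[(4R,7R)-4-methyl-7-(prop-1-en-2-yl)-2,3,3a,4,5,6,7,8-octahydroazulen-1-yl]oxy}silane | C=C(C)[C@@H]1CC[C@@H](C)C2CCC(O[Si](C)(C)C)=C2C1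
F9 | step 9 | (1S,4R,7R)-4-methyl-7-(prop-1-en-2-yl)-1,2,3,4,5,6,7,8-octahydroazulen-1-ol | C=C(C)[C@@H]1CC[C@@H](C)C2=C(C1)[C@@H](O)CC2
F10 | step 9 | 2,3-O-[4-hydroxyguai-11-ene-1,5-diyl] diether of catechol 13 (O3–C1, O2–C5; C1, C5, C7, C10 as in 16; 4-OH cis to the C5 oxygen) | C=C(C)[C@@H]1CC[C@@H](C)[C@@]23CC[C@H](O)[C@]2(C1)Oc1cc2c(c(C)c1O3)C(=O)C=C1[C@@]2(C)CC[C@@]2(C)[C@@H]3C[C@](C)(C(=O)OC)CC[C@]3(C)CC[C@]12C
F11 | step 9 | 2,3-O-[4-oxoguai-11-ene-1,5-diyl] diether of catechol 13 (C1, C5, C7, C10 as in 16) | C=C(C)[C@@H]1CC[C@@H](C)[C@@]23CCC(=O)[C@]2(C1)Oc1cc2c(c(C)c1O3)C(=O)C=C1[C@@]2(C)CC[C@@]2(C)[C@@H]3C[C@](C)(C(=O)OC)CC[C@]3(C)CC[C@]12C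
F12 | step 9 | 2,3-O-[4-(trifluoromethanesulfonyloxy)guaia-3,11-diene-1,5-diyl] diether of catechol 13 (C1, C5, C7, C10 as in 16) | C=C(C)[C@@H]1CC[C@@H](C)[C@@]23CC=C(OS(=O)(=O)C(F)(F)F)[C@]2(C1)Oc1cc2c(c(C)c1O3)C(=O)C=C1[C@@]2(C)CC[C@@]2(C)[C@@H]3C[C@](C)(C(=O)OC)CC[C@]3(C)CC[C@]12C
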